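The cyclohexane ring is disconnected at C5–C6, the aldol-type bond between the carbinol carbon C5 and the methylene C6 beside the C1 carbonyl. The key step is an all-carbon counterpart of the acylketene/enol ether hetero-Diels–Alder reaction: 3-ethoxycyclobutenone opens to an ethoxyvinylketene, which takes up benzyl vinyl ether and closes the carbocycle at C5–C6. One operation assembles all six ring carbons with the 1,3,5-oxygen pattern (oxygens on C1, C3 and C5) that the key step exploits. The precursor is a four-membered enone plus an enol ether. Hydrolysis, C-acylation at C2 with a Wittig-derived acid and one global hydrogenation complete the route.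

Key step: step 2

Remark: C5 is stereogenic only in the ring-enol tautomer drawn; proton transfer between the C1 and C3 oxygens (through the triketone or the exocyclic enol) converts that tautomer into its mirror image, so the route delivers the equilibrating compound and no step can or need fix C5.

Numbering (target ring): C1 and C3 are the oxygen-bearing sp2 ring carbons, C2 carries the acyl group, C4 and C6 are the CH2 groups, C5 is the carbinol carbon, and C6 lies between C1 and C5. In step 2 the cyclobutenone supplies C3 (C=O), C2, C1 (C–OEt) and C6; benzyl vinyl ether supplies C4 and C5.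

Step 1
Reactants: 1 3,4-bis(benzyloxy)benzaldehyde; 2 (7-carboxyheptyl)triphenylphosphonium bromide
Product: 4 (8Z)-9-[3,4-bis(benzyloxy)phenyl]non-8-enoic acid, via ylide carboxylate 3 (not isolated)
Conditions: 2, NaN(SiMe3)2 (2.1 equiv), THF, 0 °C; then 1, −78 °C → rt; 1 M HCl work-up
Reagents that add atoms: none
Why: Wittig olefination of the non-stabilised ylide (generated as its carboxylate salt 3) with the aryl aldehyde should give the alkene mainly as the Z isomer, and the geometry is of no consequence because step 5 saturates this double bond.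

Step 2
Reactants: 5 3-ethoxycyclobut-2-en-1-one; 6 benzyl vinyl ether
Product: 9 5-(benzyloxy)-3-ethoxycyclohex-2-en-1-one, via ethoxyvinylketene 7 (not isolated), via vinylcyclobutanone 8 (not isolated)
Conditions: 6 (5 equiv), PhMe, 110 °C (sealed tube); evaporate excess 6; then BF3·OEt2 (10 mol %), 2,6-di-tert-butylpyridine (20 mol %), CH2Cl2, −45 → 0 °C
Reagents that add atoms: none
Why: Proposed new method: at 110 °C cyclobutenone 5 should undergo 4π-electrocyclic ring opening to vinylketene 7, whose ketene carbon (C3) is attacked by the nucleophilic CH2 of enol ether 6 (C4) to give, by the usual ketene–enol ether [2+2] mode, the donor–acceptor cyclobutanone 8; BF3·OEt2 should then ionise its C2–C5 bond to a zwitterion (benzyloxycarbenium ion at C5, 2-ethoxydienolate over O–C3–C2–C1–C6) that recloses at the terminal carbon C6. The closest known reaction types are the acylketene–vinyl ether hetero-Diels–Alder reaction (of which this is the all-carbon version), the cyclobutenone–alkynyl ether benzannulation through vinylketenes, and the Lewis-acid opening of 3-alkoxycyclobutanones to 1,4-zwitterions. The four-membered ring of 8 closes by [2+2] cycloaddition, the six-membered ring of 9 by 6-(enolendo)-exo-trig attack of C6 on the oxocarbenium carbon C5, overall a formal [4+2] annulation or a 1,3-shift of C5 from C2 to C6. The new stereocentre C5 is formed racemic and uncontrolled, which is harmless because C5 ceases to be stereogenic in dione 10. The step needs γ- (C6) over α- (C2) closure and C2–C5 heterolysis in place of an acyl shift: the benzyloxy donor on C5, the ketone acceptor and the catalytic Lewis acid make α-closure reversible, only the zwitterion with C1 and C4 cis across C2=C3 can reach C6, and closure there is irreversible because it trades ring strain for a conjugated vinylogous ester.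

Step 3
Reactants: 9 5-(benzyloxy)-3-ethoxycyclohex-2-en-1-one
Product: 10 5-(benzyloxy)cyclohexane-1,3-dione
Conditions: 1 M aq. HCl, THF, 0 °C → rt
Reagents that add atoms: water, O
Why: Acid-catalysed hydrolysis of the vinylogous ester (β-alkoxy enone) by addition of water at C1 and loss of ethanol should free the 1,3-dione, in which C4 and C6 become equivalent and C5 is no longer stereogenic; dilute acid at or below room temperature should leave the C5 benzyl ether in place.

Step 4
Reactants: 10 5-(benzyloxy)cyclohexane-1,3-dione; 4 (8Z)-9-[3,4-bis(benzyloxy)phenyl]non-8-enoic acid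
Product: 12 5-(benzyloxy)-2-{(8Z)-9-[3,4-bis(benzyloxy)phenyl]non-8-enoyl}-3-hydroxycyclohex-2-en-1-one, via enol ester 11 (not isolated)
Conditions: DCC (1.2 equiv), DMAP (0.3 equiv), CH2Cl2, 0 °C → rt
Reagents that add atoms: none
Why: Carbodiimide (Steglich-type) O-acylation of the dione enol should give enol ester 11, which DMAP converts by O-to-C acyl migration (Fries-type rearrangement of an enol ester) into the 2-acyl-1,3-dione, the thermodynamic sink as its hydrogen-bonded enol, without touching the alkene or the benzyl ethers.

Step 5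
Reactants: 12 5-(benzyloxy)-2-{(8Z)-9-[3,4-bis(benzyloxy)phenyl]non-8-enoyl}-3-hydroxycyclohex-2-en-1-one
Product: 13 2-[9-(3,4-dihydroxyphenyl)nonanoyl]-3,5-dihydroxycyclohex-2-en-1-one (target)
Conditions: H2 (1 atm), 10% Pd/C, EtOAc/MeOH, rt
Reagents that add atoms: none
Why: Heterogeneous hydrogenation over Pd/C should saturate the C8–C9 double bond and hydrogenolyse the two aryl benzyl ethers and the C5 benzyl ether in one neutral operation that avoids acid-promoted dehydration to the 2-acylresorcinol; the C5 configuration needs no control for the reason given in the remark.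

Compound list
1 | 3,4-bis(benzyloxy)benzaldehyde | O=Cc1ccc(OCc2ccccc2)c(OCc2ccccc2)c1 | starting material
2 | (7-carboxyheptyl)triphenylphosphonium bromide | [Br-].OC(=O)CCCCCCC[P+](c1ccccc1)(c1ccccc1)c1ccccc1 | starting material
3 | sodium 8-(triphenyl-λ5-phosphanylidene)octanoate (ylide carboxylate) | [Na+].[O-]C(=O)CCCCCCC=P(c1ccccc1)(c1ccccc1)c1ccccc1 | intermediate
4 | (8Z)-9-[3,4-bis(benzyloxy)phenyl]non-8-enoic acid (Z expected as major isomer) | OC(=O)CCCCCC/C=C\c1ccc(OCc2ccccc2)c(OCc2ccccc2)c1 | intermediate
5 | 3-ethoxycyclobut-2-en-1-one | CCOC1=CC(=O)C1 | starting material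
6 | benzyl vinyl ether | C=COCc1ccccc1 | starting material
7 | 3-ethoxybuta-1,3-dien-1-one (ethoxyvinylketene) | CCOC(=C)C=C=O | intermediate
8 | 3-(benzyloxy)-2-(1-ethoxyethenyl)cyclobutan-1-one (racemic, cis/trans mixture) | CCOC(=C)C1C(OCc2ccccc2)CC1=O | intermediate
9 | 5-(benzyloxy)-3-ethoxycyclohex-2-en-1-one (racemic) | CCOC1=CC(=O)CC(OCc2ccccc2)C1 | intermediate
10 | 5-(benzyloxy)cyclohexane-1,3-dione | O=C1CC(=O)CC(OCc2ccccc2)C1 | intermediate
11 | 5-(benzyloxy)-3-oxocyclohex-1-en-1-yl (8Z)-9-[3,4-bis(benzyloxy)phenyl]non-8-enoate (racemic) | O=C(CCCCCC/C=C\c1ccc(OCc2ccccc2)c(OCc2ccccc2)c1)OC1=CC(=O)CC(OCc2ccccc2)C1 | intermediate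
12 | 5-(benzyloxy)-2-{(8Z)-9-[3,4-bis(benzyloxy)phenyl]non-8-enoyl}-3-hydroxycyclohex-2-en-1-one (C5 not configurationally stable) | O=C(CCCCCC/C=C\c1ccc(OCc2ccccc2)c(OCc2ccccc2)c1)C1=C(O)CC(OCc2ccccc2)CC1=O | intermediate
13 | 2-[9-(3,4-dihydroxyphenyl)nonanoyl]-3,5-dihydroxycyclohex-2-en-1-one, drawn tautomer with the C5 descriptor as given | O=C(CCCCCCCCc1ccc(O)c(O)c1)C1=C(O)C[C@H](O)CC1=O | target

Total step count: 5. Longest linear sequence: 4 steps (steps 2 to 5, from 5 and 6); step 1 is a one-step branch that joins at step 4.

Steps most likely to fail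

Step 2 (key step, new method). The vinylketene 7 may dimerise before it meets 6. The zwitterion may also be diverted, by proton loss to an open-chain benzyloxyvinyl ketone or by an acyl shift in place of C2–C5 heterolysis, so that the carbocycle does not close at C5–C6. The fallback uses known reaction types only, sets out from 6 and returns at 10. Compound 6 is heated in PhMe at 110 °C with commercial 6-(chloromethyl)-2,2-dimethyl-4H-1,3-dioxin-4-one, which loses acetone to give (chloroacetyl)ketene F1. The acylketene hetero-Diels–Alder reaction of F1 with 6 gives 2-(benzyloxy)-6-(chloromethyl)-2,3-dihydro-4H-pyran-4-one F2. Zn dust, Me3SiCl and TMEDA in THF (a vinylogous Reformatsky-type reductive silylation) turn F2 into the exocyclic enol acetal 2-(benzyloxy)-6-methylidene-4-(trimethylsilyloxy)-3,6-dihydro-2H-pyran F3. Catalytic Me3SiOTf in CH2Cl2 at −78 °C then effects a Ferrier-type (Petasis–Ferrier) carbocyclisation: the endocyclic acetal C–O bond ionises and the silyloxydiene terminus adds to the benzyloxycarbenium carbon, again closing C5–C6, to give 5-(benzyloxy)-3-(trimethylsilyloxy)cyclohex-2-en-1-one F4. Aqueous work-up delivers dione 10, so step 3 is bypassed as well.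

Step 3. Acid may promote loss of benzyl alcohol from C5 of 9 or 10, followed by aromatisation to a resorcinol. The fallback sets out from 5 and returns at 10. Vinylogous transesterification of 5 with benzyl alcohol (PPTS, PhMe, 40 °C, ethanol removed) gives 3-(benzyloxy)cyclobut-2-en-1-one F5. Under the conditions of step 2, F5 passes through 3-(benzyloxy)buta-1,3-dien-1-one F6 and 3-(benzyloxy)-2-[1-(benzyloxy)ethenyl]cyclobutan-1-one F7 to 3,5-bis(benzyloxy)cyclohex-2-en-1-one F8. The enol benzyl ether alone is then hydrogenolysed (H2, 10% Pd/C, pyridine, EtOAc; the amine suppresses cleavage of the alkyl benzyl ether) to give 10 without any acid.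

Step 5. Hydrogenolysis may stall at the secondary C5 benzyl ether, and forcing it may over-reduce the enolised triketone or cause dehydration to the 2-acylresorcinol. The fallback sets out from 12 and returns at 13. A short hydrogenation (H2, 10% Pd/C, EtOAc) that only saturates the alkene and cleaves the two aryl benzyl ethers gives 5-(benzyloxy)-2-[9-(3,4-dihydroxyphenyl)nonanoyl]-3-hydroxycyclohex-2-en-1-one F9. The remaining ether is then cleaved non-reductively with BCl3 and pentamethylbenzene (cation scavenger) in CH2Cl2 at −78 °C to give 13.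

Further compounds
F1 | step 2 | 4-chloro-3-oxobut-1-en-1-one ((chloroacetyl)ketene) | O=C=CC(=O)CCl
F2 | step 2 | 2-(benzyloxy)-6-(chloromethyl)-2,3-dihydro-4H-pyran-4-one | O=C1CC(OCc2ccccc2)OC(CCl)=C1
F3 | step 2 | 2-(benzyloxy)-6-methylidene-4-(trimethylsilyloxy)-3,6-dihydro-2H-pyran | C=C1C=C(O[Si](C)(C)C)CC(OCc2ccccc2)O1
F4 | step 2 | 5-(benzyloxy)-3-(trimethylsilyloxy)cyclohex-2-en-1-one | C[Si](C)(C)OC1=CC(=O)CC(OCc2ccccc2)C1
F5 | step 3 | 3-(benzyloxy)cyclobut-2-en-1-one | O=C1C=C(OCc2ccccc2)C1
F6 | step 3 | 3-(benzyloxy)buta-1,3-dien-1-one | C=C(OCc1ccccc1)C=C=O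
F7 | step 3 | 3-(benzyloxy)-2-[1-(benzyloxy)ethenyl]cyclobutan-1-one | C=C(OCc1ccccc1)C1C(OCc2ccccc2)CC1=O
F8 | step 3 | 3,5-bis(benzyloxy)cyclohex-2-en-1-one | O=C1C=C(OCc2ccccc2)CC(OCc2ccccc2)C1
F9 | step 5 | 5-(benzyloxy)-2-[9-(3,4-dihydroxyphenyl)nonanoyl]-3-hydroxycyclohex-2-en-1-one | O=C(CCCCCCCCc1ccc(O)c(O)c1)C1=C(O)CC(OCc2ccccc2)CC1=O
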